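The flavone is cut at the C2–C1′ bond between the pyranone ring and the trimethoxyphenyl ring. The key step exploits the C2–H of a 3,5,7-trimethoxychromone. Flanked by ring oxygen O1 and the C3 methoxy group, it is the most acidic C–H, so a TMP-zinc amide turns this normally electrophilic β-carbon of the vinylogous ester into a nucleophile (polarity reversal). Negishi coupling with 1-bromo-2,3,4-trimethoxybenzene then forges the bond in the same pot. The precursor is a simple C2-unsubstituted chromone made in two steps. The 8-OH is introduced last, para to the unmasked 5-OH, by Elbs persulfate oxidation.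

Key step: step 3

Remark: the target has no stereocentre and no stereogenic double bond, so no stereocontrol is required. Compounds 1, 2 and 6 and TMPZnCl·LiCl (THF solution) are taken as commercial.

Step 1
Reactants: 1 3,5-dimethoxyphenol; 2 methoxyacetic acid
Product: 3 1-(2-hydroxy-4,6-dimethoxyphenyl)-2-methoxyethan-1-one
Conditions: BF3·OEt2 (as solvent), 85 °C; then aq. NaOAc
Reagents that add atoms: none
Why: BF3-mediated Friedel–Crafts acylation (aryl ester formation and Fries-type ortho migration) should place the methoxyacetyl group ortho to the phenol, because the difluoroboron chelate between phenolic oxygen and the new carbonyl favours that position and the two ortho positions of 1 are equivalent.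

Step 2
Reactants: 3 1-(2-hydroxy-4,6-dimethoxyphenyl)-2-methoxyethan-1-one
Product: 5 3,5,7-trimethoxy-4H-chromen-4-one, via enaminone 4 (not isolated)
Conditions: DMF-DMA, toluene, 100 °C; then aq. HCl, CH2Cl2, rt
Reagents that add atoms: N,N-dimethylformamide dimethyl acetal, COC(OC)N(C)C
Why: Enaminone condensation at the α-methoxymethylene, followed by acid-promoted intramolecular conjugate addition of the phenol and loss of dimethylamine (the enaminone route to chromones and isoflavones), should close the pyranone ring and leave C2 as a C–H.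

Step 3
Reactants: 5 3,5,7-trimethoxy-4H-chromen-4-one; 6 1-bromo-2,3,4-trimethoxybenzene
Product: 8 3,5,7-trimethoxy-2-(2,3,4-trimethoxyphenyl)-4H-chromen-4-one, via C2-zincated chromone 7 (not isolated)
Conditions: TMPZnCl·LiCl (1.3 equiv), THF, 25 °C; then 6, Pd(OAc)2 (2 mol%), SPhos (4 mol%), 55 °C
Reagents that add atoms: none
Why: TMPZnCl·LiCl should remove the C2–H of the pyranone ring, the most acidic C–H of 5 because it is α to ring oxygen O1 and ortho to the 3-OMe group, to give the C2-zinc species 7. Pd(0)/SPhos then inserts into the C–Br bond of 6, and transmetalation from zinc followed by reductive elimination forms the C2–C1′ bond. The closest known reaction type is the TMP-zinc C2-metalation of chromones followed by Negishi arylation to flavones. No ring is closed and no stereocentre is formed. The step needs site selectivity for C2–H over the A-ring C6–H and C8–H, which the mild zinc amide and the methoxy-blocked C3 position should secure. The aryl regiochemistry is fixed by the bromine position in 6, and SPhos is chosen because the new bond is flanked by the 3-OMe and 2′-OMe groups.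

Step 4
Reactants: 8 3,5,7-trimethoxy-2-(2,3,4-trimethoxyphenyl)-4H-chromen-4-one
Product: 9 5-hydroxy-3,7-dimethoxy-2-(2,3,4-trimethoxyphenyl)-4H-chromen-4-one
Conditions: BCl3 (1.1 equiv), CH2Cl2, −78 → 0 °C; then aq. NaHCO3
Reagents that add atoms: none
Why: Boron trichloride should bind the C4 carbonyl and cleave only the peri 5-OMe through a six-membered chelate (the selective 5-O-demethylation of polymethoxyflavones), with one equivalent at low temperature sparing the 3-OMe and the B-ring ethers.

Step 5
Reactants: 9 5-hydroxy-3,7-dimethoxy-2-(2,3,4-trimethoxyphenyl)-4H-chromen-4-one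
Product: 11 5,8-dihydroxy-3,7-dimethoxy-2-(2,3,4-trimethoxyphenyl)-4H-chromen-4-one (target), via potassium flavon-8-yl sulfate 10 (not isolated)
Conditions: K2S2O8, aq. KOH, pyridine, 0 → 20 °C; then HCl, Na2SO3, 80 °C
Reagents that add atoms: potassium peroxodisulfate, [K+].[K+].[O-]S(=O)(=O)OOS(=O)(=O)[O-]
Why: In the Elbs persulfate oxidation the 5-phenolate should attack a peroxide oxygen of peroxodisulfate through its para carbon C8, and acidic hydrolysis of the resulting aryl sulfate under reducing conditions releases the 8-OH, as in the classical 8-hydroxylation of 5-hydroxy-7-methoxyflavonol methyl ethers.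

Compound list
1 | 3,5-dimethoxyphenol | COc1cc(O)cc(OC)c1 | starting material
2 | methoxyacetic acid | COCC(=O)O | starting material
3 | 1-(2-hydroxy-4,6-dimethoxyphenyl)-2-methoxyethan-1-one | COCC(=O)c1c(O)cc(OC)cc1OC | intermediate
4 | (Z)-3-(dimethylamino)-1-(2-hydroxy-4,6-dimethoxyphenyl)-2-methoxyprop-2-en-1-one (geometry shown is of no consequence) | CN(C)/C=C(\OC)C(=O)c1c(O)cc(OC)cc1OC | intermediate
5 | 3,5,7-trimethoxy-4H-chromen-4-one | COc1cc(OC)c2c(=O)c(OC)coc2c1 | intermediate
6 | 1-bromo-2,3,4-trimethoxybenzene | COc1ccc(Br)c(OC)c1OC | starting material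
7 | (3,5,7-trimethoxy-4-oxo-4H-chromen-2-yl)zinc chloride (LiCl complex) | COc1cc(OC)c2c(=O)c(OC)c([Zn]Cl)oc2c1 | intermediate
8 | 3,5,7-trimethoxy-2-(2,3,4-trimethoxyphenyl)-4H-chromen-4-one | COc1ccc(-c2oc3cc(OC)cc(OC)c3c(=O)c2OC)c(OC)c1OC | intermediate
9 | 5-hydroxy-3,7-dimethoxy-2-(2,3,4-trimethoxyphenyl)-4H-chromen-4-one | COc1ccc(-c2oc3cc(OC)cc(O)c3c(=O)c2OC)c(OC)c1OC | intermediate
10 | potassium 5-hydroxy-3,7-dimethoxy-4-oxo-2-(2,3,4-trimethoxyphenyl)-4H-chromen-8-yl sulfate | COc1ccc(-c2oc3c(OS(=O)(=O)[O-])c(OC)cc(O)c3c(=O)c2OC)c(OC)c1OC.[K+] | intermediate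
11 | 5,8-dihydroxy-3,7-dimethoxy-2-(2,3,4-trimethoxyphenyl)-4H-chromen-4-one | COc1ccc(-c2oc3c(O)c(OC)cc(O)c3c(=O)c2OC)c(OC)c1OC | target

Total step count: 5
Longest linear sequence: 5 steps (1 → 3 → 5 → 8 → 9 → 11)

Steps most likely to fail

Step 3 (key step). Zincation may be incomplete or may stray to the A-ring C6–H or C8–H, or the hindered C2-zinc species may transmetalate slowly, so that protodezincation and homocoupling outrun cross-coupling. The fallback sets out from 5 and 6 and comes back at 8, and it returns both partners to their native polarity. Bromide 6 would be converted with magnesium in THF into (2,3,4-trimethoxyphenyl)magnesium bromide F1. Chromone 5 would be activated with TMSOTf (CH2Cl2/THF, −78 °C) as 3,5,7-trimethoxy-4-(trimethylsilyloxy)chromenylium triflate F2, whose C2 is strongly electrophilic. Addition of F1 to C2 of F2 should give racemic 3,5,7-trimethoxy-2-(2,3,4-trimethoxyphenyl)-4-(trimethylsilyloxy)-2H-chromene F3. DDQ (CH2Cl2, 0 °C) should then abstract the doubly activated C2 hydride and, after loss of the silyl group, give flavone 8.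

Step 5. Conversion of the hydrogen-bonded 5-phenol may be low, and the flavone may suffer oxidative or alkaline degradation during the long exposure to persulfate and base. The fallback sets out from 9 and comes back at 11. Teuber oxidation of the para-unsubstituted phenol with Fremy's salt (KH2PO4 buffer, aqueous acetone) should give 3,7-dimethoxy-2-(2,3,4-trimethoxyphenyl)-4H-chromene-4,5,8-trione F4. Reduction of this quinone with Na2S2O4 (EtOAc/H2O) should give the hydroquinone 11.

Step 4. Site selectivity among six methyl ethers may be lost, in particular by chelation-assisted cleavage of the central 3′-OMe of the vicinal trimethoxy B ring. The fallback sets out from 5 and comes back at 9, and it unmasks the 5-oxygen before the B ring is present. BCl3 (CH2Cl2, −78 → 0 °C) on 5, which carries no vicinal trimethoxy unit, should give 5-hydroxy-3,7-dimethoxy-4H-chromen-4-one F5. Benzylation (BnBr, K2CO3, DMF) should give 5-(benzyloxy)-3,7-dimethoxy-4H-chromen-4-one F6. Zincation with TMPZnCl·LiCl to the C2-zinc species [5-(benzyloxy)-3,7-dimethoxy-4-oxo-4H-chromen-2-yl]zinc chloride F7, and Negishi coupling with 6 as in step 3, should give 5-(benzyloxy)-3,7-dimethoxy-2-(2,3,4-trimethoxyphenyl)-4H-chromen-4-one F8. Hydrogenolysis (H2, Pd/C, EtOAc) should then release 9 under neutral conditions.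

Further compounds
F1 | step 3 | (2,3,4-trimethoxyphenyl)magnesium bromide | COc1ccc([Mg]Br)c(OC)c1OC
F2 | step 3 | 3,5,7-trimethoxy-4-(trimethylsilyloxy)chromenylium trifluoromethanesulfonate | COc1cc(OC)c2c(O[Si](C)(C)C)c(OC)c[o+]c2c1.[O-]S(=O)(=O)C(F)(F)F
F3 | step 3 | 3,5,7-trimethoxy-2-(2,3,4-trimethoxyphenyl)-4-(trimethylsilyloxy)-2H-chromene (racemic) | COc1cc(OC)c2c(c1)OC(c1ccc(OC)c(OC)c1OC)C(OC)=C2O[Si](C)(C)C
F4 | step 5 | 3,7-dimethoxy-2-(2,3,4-trimethoxyphenyl)-4H-chromene-4,5,8-trione | COC1=C(c2ccc(OC)c(OC)c2OC)OC2=C(C1=O)C(=O)C=C(OC)C2=O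
F5 | step 4 | 5-hydroxy-3,7-dimethoxy-4H-chromen-4-one | COc1cc(O)c2c(=O)c(OC)coc2c1
F6 | step 4 | 5-(benzyloxy)-3,7-dimethoxy-4H-chromen-4-one | COc1cc(OCc3ccccc3)c2c(=O)c(OC)coc2c1
F7 | step 4 | [5-(benzyloxy)-3,7-dimethoxy-4-oxo-4H-chromen-2-yl]zinc chloride | COc1cc(OCc3ccccc3)c2c(=O)c(OC)c([Zn]Cl)oc2c1
F8 | step 4 | 5-(benzyloxy)-3,7-dimethoxy-2-(2,3,4-trimethoxyphenyl)-4H-chromen-4-one | COc1ccc(-c2oc3cc(OC)cc(OCc4ccccc4)c3c(=O)c2OC)c(OC)c1OC
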